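## Retrosynthetic overview

1. The target is cut into two achiral halves of 23 heavy atoms each. Fragment A is a 4-methyl-2H-pyranoquinolinone, nucleophilic at C3 and then at its 4-CH3 carbon. Fragment B is a 2-methoxy-2-methyl-2H-pyranoquinolinone ketal, a masked 2-methylpyrylium that is electrophilic at C4 and then at C2. The last step joins them in one chiral-acid cation cascade (formal 3+3 annulation) that makes C3(A)–C4(B) and CH3(A)–C2(B).
2. Fragment A comes from a 2,2-dimethylpyranone (MeMgBr, dehydration), itself from the common quinolone and 3-methylbut-2-enoic acid.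
3. Fragment B comes from the (E)-3-(3-oxobutenyl)quinolone (ketalisation), itself from the common quinolone and 4-methoxybut-3-en-2-one.
4. The common quinolone (4-hydroxy-7,8-dimethoxy-1-methylquinolin-2-one) comes from 2,3-dimethoxy-N-methylaniline and an activated malonate; the aniline comes from veratrole and catechol.
5. Ring order: pyridone ring, then pyran ring A and pyran ring B in parallel, then the cyclohexene ring, whose closure also makes pyran ring B a bridged bicycle and sets all three stereocentres.

Assumption: locants follow pyrano[3,2-c]quinoline numbering (O1, C2–C4, C5=O, N6), and the (R)-acid in step 9 is taken to give the drawn enantiomer (the (S)-acid is used if the product proves antipodal by ECD or X-ray).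

## Route

Step 1
Reactants: 1 catechol
Product: 2 1,2-dimethoxybenzene
Conditions: MeI (2.5 equiv), K2CO3, acetone, reflux
Reagents that add atoms: iodomethane, CI
Why: Double Williamson ether synthesis of the catecholate; no stereocentre is formed.

Step 2
Reactants: 2 1,2-dimethoxybenzene
Product: 4 2,3-dimethoxy-N-methylaniline, via (2,3-dimethoxyphenyl)lithium 3 (not isolated)
Conditions: n-BuLi, TMEDA, Et2O, 0 °C → rt; then MeN(Li)OMe (from MeNHOMe and MeLi, THF, −78 °C), −78 → −15 °C; H2O
Reagents that add atoms: N,O-dimethylhydroxylamine, CNOC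
Why: Directed ortho-metalation puts lithium next to OMe, and electrophilic amination of the aryllithium with a lithium N-methyl-methoxyamide (Beak-type displacement of methoxide at nitrogen) gives the secondary aniline directly.

Step 3
Reactants: 5 malonic acid
Product: 6 bis(2,4,6-trichlorophenyl) malonate
Conditions: 2,4,6-trichlorophenol (2 equiv), POCl3, 100 °C
Reagents that add atoms: 2,4,6-trichlorophenol, Oc1c(Cl)cc(Cl)cc1Cl
Why: POCl3-mediated esterification gives the activated aryl malonate that acylates weakly nucleophilic N-alkylanilines cleanly.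

Step 4
Reactants: 4 2,3-dimethoxy-N-methylaniline; 6 bis(2,4,6-trichlorophenyl) malonate
Product: 8 4-hydroxy-7,8-dimethoxy-1-methylquinolin-2(1H)-one, via aryl malonamate 7 (not isolated)
Conditions: Ph2O, 220 °C, 1 h (1:1)
Reagents that add atoms: none
Why: Thermal cyclocondensation (N-acylation, then intramolecular C-acylation through the acylketene) closes the pyridone ring at the only free ortho position, which is para to a methoxy group.

Step 5
Reactants: 8 4-hydroxy-7,8-dimethoxy-1-methylquinolin-2(1H)-one; 9 3-methylbut-2-enoic acid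
Product: 11 7,8-dimethoxy-2,2,6-trimethyl-2,3-dihydro-4H-pyrano[3,2-c]quinoline-4,5(6H)-dione, via C3-acylated quinolone 10 (not isolated)
Conditions: P2O5/MeSO3H (1:10 w/w), 70 °C
Reagents that add atoms: none
Why: Friedel–Crafts-type acylation of the enol carbon C3 by the acylium ion, then acid-catalysed oxa-Michael closure of the 4-OH onto the β,β-dimethyl enone, builds pyran ring A as in chromanone syntheses.

Step 6
Reactants: 11 7,8-dimethoxy-2,2,6-trimethyl-2,3-dihydro-4H-pyrano[3,2-c]quinoline-4,5(6H)-dione
Product: 13 7,8-dimethoxy-2,2,4,6-tetramethyl-2H-pyrano[3,2-c]quinolin-5(6H)-one, via tertiary carbinol 12 (not isolated)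
Conditions: MeMgBr (1.5 equiv), THF, −40 → 0 °C; then 2 M HCl, rt
Reagents that add atoms: methylmagnesium bromide, C[Mg]Br
Why: Grignard 1,2-addition to the ketone (the quinolone amide carbonyl is vinylogously deactivated and 11 has no acidic H), then E1 dehydration of the oxygen-stabilised tertiary carbinol to the conjugated endocyclic alkene.

Step 7
Reactants: 8 4-hydroxy-7,8-dimethoxy-1-methylquinolin-2(1H)-one; 14 (E)-4-methoxybut-3-en-2-one
Product: 15 4-hydroxy-7,8-dimethoxy-1-methyl-3-[(E)-3-oxobut-1-en-1-yl]quinolin-2(1H)-one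
Conditions: DABCO (20 mol %), MeCN, 60 °C
Reagents that add atoms: none
Why: Base-catalysed vinylic substitution (conjugate addition–elimination of methoxide) by the soft C3 nucleophile gives the thermodynamic E-enone, which sits as a stabilised vinylogous-acid anion and so resists a second addition.

Step 8
Reactants: 15 4-hydroxy-7,8-dimethoxy-1-methyl-3-[(E)-3-oxobut-1-en-1-yl]quinolin-2(1H)-one
Product: 16 2,7,8-trimethoxy-2,6-dimethyl-2H-pyrano[3,2-c]quinolin-5(6H)-one (racemic ketal)
Conditions: HC(OMe)3 (5 equiv), CSA (10 mol %), CH2Cl2, rt → 40 °C; Et3N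
Reagents that add atoms: trimethyl orthoformate, COC(OC)OC
Why: Acid-catalysed E/Z isomerisation, hemiketalisation and ketal exchange trap the Z-enone as the cyclic mixed ketal (pyran ring B), a storable precursor of the 2-methylpyrylium ion; its stereocentre is lost on ionisation.

Step 9
Reactants: 13 7,8-dimethoxy-2,2,4,6-tetramethyl-2H-pyrano[3,2-c]quinolin-5(6H)-one (fragment A); 16 2,7,8-trimethoxy-2,6-dimethyl-2H-pyrano[3,2-c]quinolin-5(6H)-one (fragment B)
Product: 19 CNP0237003.1, via pyrylium ion pair 17 (not isolated), via exocyclic-diene mono-adduct 18 (not isolated)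
Conditions: (R)-3,3′-bis(2,4,6-triisopropylphenyl)-BINOL N-triflylphosphoramide (10 mol %), 5 Å molecular sieves, toluene, −30 °C → rt; 16 added slowly to 13 (1.3 equiv)
Reagents that add atoms: none
Why: Formal (3+3) annulation by asymmetric counter-anion catalysis: the acid ionises 16 to pyrylium 17, whose C4 is attacked by C3 of 13 on the face left open by the chiral anion (sets the CH bearing quinolone B, R); loss of a methyl proton gives diene 18, protonation of its enol ether gives an oxocarbenium at C2 that the diene terminus captures in a vinylogous Prins closure, which can only bridge syn (fixes the quaternary C–O centre, S), and the ring-fusion CH settles under reversible protonation with CMe2O anti to quinolone B (S, trans).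

## Compound list

1 | catechol | Oc1ccccc1O | starting material
2 | 1,2-dimethoxybenzene (veratrole) | COc1ccccc1OC | intermediate
3 | (2,3-dimethoxyphenyl)lithium | [Li]c1cccc(OC)c1OC | intermediate
4 | 2,3-dimethoxy-N-methylaniline | CNc1cccc(OC)c1OC | intermediate
5 | malonic acid | OC(=O)CC(=O)O | starting material
6 | bis(2,4,6-trichlorophenyl) malonate | O=C(CC(=O)Oc1c(Cl)cc(Cl)cc1Cl)Oc1c(Cl)cc(Cl)cc1Cl | intermediate
7 | 2,4,6-trichlorophenyl 3-[(2,3-dimethoxyphenyl)(methyl)amino]-3-oxopropanoate | COc1cccc(N(C)C(=O)CC(=O)Oc2c(Cl)cc(Cl)cc2Cl)c1OC | intermediate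
8 | 4-hydroxy-7,8-dimethoxy-1-methylquinolin-2(1H)-one | COc1ccc2c(O)cc(=O)n(C)c2c1OC | intermediate
9 | 3-methylbut-2-enoic acid | CC(C)=CC(=O)O | starting material
10 | 4-hydroxy-7,8-dimethoxy-1-methyl-3-(3-methylbut-2-enoyl)quinolin-2(1H)-one | COc1ccc2c(O)c(C(=O)C=C(C)C)c(=O)n(C)c2c1OC | intermediate
11 | 7,8-dimethoxy-2,2,6-trimethyl-2,3-dihydro-4H-pyrano[3,2-c]quinoline-4,5(6H)-dione | COc1ccc2c3OC(C)(C)CC(=O)c3c(=O)n(C)c2c1OC | intermediate
12 | 4-hydroxy-7,8-dimethoxy-2,2,4,6-tetramethyl-3,4-dihydro-2H-pyrano[3,2-c]quinolin-5(6H)-one (racemic) | COc1ccc2c3OC(C)(C)CC(C)(O)c3c(=O)n(C)c2c1OC | intermediate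
13 | 7,8-dimethoxy-2,2,4,6-tetramethyl-2H-pyrano[3,2-c]quinolin-5(6H)-one (fragment A) | COc1ccc2c3OC(C)(C)C=C(C)c3c(=O)n(C)c2c1OC | intermediate
14 | (E)-4-methoxybut-3-en-2-one | CO/C=C/C(C)=O | starting material
15 | 4-hydroxy-7,8-dimethoxy-1-methyl-3-[(E)-3-oxobut-1-en-1-yl]quinolin-2(1H)-one | CC(=O)/C=C/c1c(O)c2ccc(OC)c(OC)c2n(C)c1=O | intermediate
16 | 2,7,8-trimethoxy-2,6-dimethyl-2H-pyrano[3,2-c]quinolin-5(6H)-one (racemic ketal, fragment B) | COc1ccc2c3OC(C)(OC)C=Cc3c(=O)n(C)c2c1OC | intermediate
17 | 7,8-dimethoxy-2,6-dimethyl-5-oxo-5,6-dihydropyrano[3,2-c]quinolin-1-ium (cation of the chiral phosphoramidate ion pair) | CC1=[O+]C2=C(C=C1)C(=O)N(C)c1c(OC)c(OC)ccc12 | intermediate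
18 | (3S)-3-[(4R)-7,8-dimethoxy-2,6-dimethyl-5-oxo-5,6-dihydro-4H-pyrano[3,2-c]quinolin-4-yl]-7,8-dimethoxy-2,2,6-trimethyl-4-methylidene-3,4-dihydro-2H-pyrano[3,2-c]quinolin-5(6H)-one | COc1ccc2c3c(c(=O)n(C)c2c1OC)C(=C)[C@H]([C@H]4C=C(C)Oc5c4c(=O)n(C)c6c(OC)c(OC)ccc56)C(C)(C)O3 | intermediate
19 | CNP0237003.1: quinolone A fused to a 2,2-dimethyl-dihydropyran whose C4 is the alkene carbon of a cyclohexene; the cyclohexene C(CH3)(O) and CH carbons are bridged by O4–C4=C3 of quinolone B; S at C(CH3)–O, R at CH–quinolone B, S at the ring-fusion CH (quinolone B and CMe2O trans) | COc1ccc2c3c(c(=O)n(C)c2c1OC)C1=C[C@]2(C)C[C@@H](c4c(c5ccc(OC)c(OC)c5n(C)c4=O)O2)[C@@H]1C(C)(C)O3 | target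

## Step count and risks

Total step count: 9. Longest linear sequence: 6 steps (1 → 2 → 4 → 5 → 6 → 9; the path 1 → 2 → 4 → 7 → 8 → 9 is equally long).

**Step 9 (most likely to fail).** Four things can go wrong:
- the enantioselectivity may be low, because the ion pair has no hydrogen-bond handle;
- the exocyclic-methylene tautomer of 13 may attack first through its CH2 and give the regioisomeric annulation;
- the cis ring-fusion epimer may form;
- 13 or 17 may self-condense.

Fallback: separate C–C bond formation from acid catalysis and obtain the enantiomer by resolution. The fallback sets out from 16 and 13. HBF4·OEt2 in Et2O converts 16 into 7,8-dimethoxy-2,6-dimethyl-5-oxo-5,6-dihydropyrano[3,2-c]quinolin-1-ium tetrafluoroborate F1. F1 and 13 with 2,6-di-tert-butylpyridine in MeCN at −40 °C have no free acid, so 13 cannot tautomerise and only its C3 can attack; this gives racemic mono-adduct, that is 18 together with its enantiomer ent-18 F2. Catalytic TfOH in CH2Cl2 then closes the bridged ring with thermodynamic control of the ring fusion. Preparative chiral SFC on an amylose tris(3,5-dimethylphenylcarbamate) phase separates the product from the enantiomer of the target ent-19 F3. The fallback returns to the route at 19.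

**Step 7.** The C-vinylation may give 2:1 adducts (a second quinolone adding to the enone or pyrylium) or O-vinylation.

Fallback: build the side chain as C1 + C3. The fallback sets out from 8. Reimer–Tiemann formylation (CHCl3, aqueous NaOH, 65 °C) gives 4-hydroxy-7,8-dimethoxy-1-methyl-2-oxo-1,2-dihydroquinoline-3-carbaldehyde F4. Claisen–Schmidt condensation of F4 with acetone (pyrrolidine cat., acetone as solvent, 40 °C) gives the E-enone. The fallback returns to the route at 15.

**Step 2.** The electrophilic amination of the hindered ortho-methoxy aryllithium may give a poor yield.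

Fallback: make the C–N bond by cross-coupling. The fallback sets out from 2, lithiated to 3 as before. Quenching 3 with 1,2-dibromoethane gives 1-bromo-2,3-dimethoxybenzene F5. Buchwald–Hartwig amination of F5 with MeNH2 (Pd2(dba)3, BrettPhos, NaOtBu, dioxane, 80 °C; BrettPhos gives selective mono-arylation) gives the aniline. The fallback returns to the route at 4.

## Further compounds

F1 | step 9 | 7,8-dimethoxy-2,6-dimethyl-5-oxo-5,6-dihydropyrano[3,2-c]quinolin-1-ium tetrafluoroborate | CC1=[O+]C2=C(C=C1)C(=O)N(C)c1c(OC)c(OC)ccc12.F[B-](F)(F)F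
F2 | step 9 | ent-18, (3R)-3-[(4S)-7,8-dimethoxy-2,6-dimethyl-5-oxo-5,6-dihydro-4H-pyrano[3,2-c]quinolin-4-yl]-7,8-dimethoxy-2,2,6-trimethyl-4-methylidene-3,4-dihydro-2H-pyrano[3,2-c]quinolin-5(6H)-one | COc1ccc2c3c(c(=O)n(C)c2c1OC)C(=C)[C@@H]([C@@H]4C=C(C)Oc5c4c(=O)n(C)c6c(OC)c(OC)ccc56)C(C)(C)O3
F3 | step 9 | ent-19, enantiomer of the target (R at C(CH3)–O, S at CH–quinolone B, R at the ring-fusion CH) | COc1ccc2c3c(c(=O)n(C)c2c1OC)C1=C[C@@]2(C)C[C@H](c4c(c5ccc(OC)c(OC)c5n(C)c4=O)O2)[C@H]1C(C)(C)O3
F4 | step 7 | 4-hydroxy-7,8-dimethoxy-1-methyl-2-oxo-1,2-dihydroquinoline-3-carbaldehyde | COc1ccc2c(O)c(C=O)c(=O)n(C)c2c1OC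
F5 | step 2 | 1-bromo-2,3-dimethoxybenzene | COc1cccc(Br)c1OC
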